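A small charge of precatalyst, 5.39% of the substrate, turns substrate and coupling partner into target in the amber flask, which is the flask asked about. The grey run is the same charge at a lower temperature.

| setting | amber | grey | flask |
|---|---|---|---|
| substrate | 0.18 M | 0.18 M | 0.18 M |
| coupling partner | 0.126 M | 0.126 M | 0.126 M |
| precatalyst | 9.7 mM | 9.7 mM | 9.7 mM |
| impurity | 1.9 mM | 1.9 mM | 1.9 mM |
| temperature | 25 °C | 10 °C | 25 °C |
| remark | the very flask that is asked about, followed so far | run made earlier |  |
| time |  |  | 40 min |

| run | time / min | target / % | substrate / % |
|---|---|---|---|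
| amber | 3.00 | 42.1 | 45.2 |
| amber | 8.00 | 48.8 | 27.3 |
| amber | 15.0 | 49.1 | 25.9 |
| amber | 40.0 | 48.9 | 25.2 |
| grey | 6.00 | 32.2 | 60.8 |
| grey | 15.0 | 50.2 | 34.4 |
| grey | 30.0 | 46.1 | 26.3 |
| grey | 80.0 | 33.5 | 25.5 |

(readings scatter by 0.3 percentage points)
- midnight: at 40 min take out 90% of the target then present, then wait 80 min
- dawn: at 40 min add coupling partner, 100% of the amount charged, then wait 80 min
- noon: change nothing and wait 80 min more
- spring: at 40 min add precatalyst, 50.0% of the amount charged, then wait 80 min
- summer: at 40 min raise the temperature by 15 K, then wait 80 min
- removed target is counted in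
- additions bring no volume worth counting
- target, in percent of the substrate first charged, at 40 min
- the option that brings most further target ("none" if no option brings more than 2 percentage points) (midnight / dawn / noon / spring / summer / none)
- target present, with what was taken out counted in, in percent of the substrate first charged, after spring
- target present, with what was taken out counted in, in percent of the substrate first charged, after summer

**The ceiling.** I ask first what the end state must be. If one coupling partner goes into each target, c(coupling partner)/c(substrate) gives a ceiling of 70.0%, with the partner as limiting reagent. As a check, amber has used 74.8% of its substrate, and the ceiling plus one substrate held per catalyst comes to 75.4%.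

**The doubt.** But amber's target rests at 48.9%, below the ceiling. Between 30.0 min and 80.0 min grey's target sinks from 46.1% to 33.5% while its substrate moves from 26.3% to 25.5%, so I take it that target passes into an unseen form, slowly in the cold and quickly enough in amber to level off by 8.00 min. Amber keeps 0.699 of what the partner allows; I call this fraction, target at rest over ceiling, the keep share.

**Dead catalyst?** Amber's flat line could also mean a dead catalyst. Yet if each impurity takes one catalyst, 80.4% of the catalyst survives, so I count it as able to work.

**The options.** Noon and spring change neither ceiling nor keep share, so target stays at 48.9%, which is also my answer for now. Midnight removes 44.0%, the remaining pool of 26.0% rebalances, and the total becomes 62.2%, a gain of 13 percentage points. Dawn lifts the partner's allowance to 140%, beyond the substrate, so the ceiling becomes the substrate charge and target reaches 69.9%, a gain of 21 points.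

**The heat.** Summer keeps the ceiling but moves the balance. The ratio of target to unseen form is 2.32 in amber and 0.918 at grey's last reading. Repeating that factor over the same 15 K gives 5.85, so target reaches 59.8%, a gain of 11 points. Grey's target may still be sinking at its last reading, so this may stand low, but I commit to dawn.

The forecast gives 48.9% now, none as best option, 46.5% after spring and 48.8% after summer, reasoning that “the loss of target must need live catalyst”.

**The result.** The flask gives 48.6%, best option dawn with 21 points more, 48.6% after spring and 59.8% after summer. Target and isomer of the product relax into balance with a half-life of 1.28 min, shorter than the 40 min waited, and at that time the flask holds 21.4% of isomer of the product.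

    coupling partner + catalyst intermediate A ⇌ catalyst intermediate B (K = 3.50 M⁻¹, k = 2.44 M⁻¹ s⁻¹, Ea = 60.0 kJ mol⁻¹, ΔH = −28.0 kJ mol⁻¹)
    catalyst intermediate B ⇌ by-product + catalyst intermediate C (K = 5.60 M, k = 0.459 s⁻¹, Ea = 71.0 kJ mol⁻¹, ΔH = −30.0 kJ mol⁻¹)
    free catalyst + impurity → spent catalyst (k = 83.5 M⁻¹ s⁻¹, Ea = 39.0 kJ mol⁻¹)
    catalyst intermediate D → free catalyst + target (k = 4.24 s⁻¹, Ea = 70.0 kJ mol⁻¹)
    substrate + free catalyst → catalyst intermediate A (k = 98.4 M⁻¹ s⁻¹, Ea = 46.0 kJ mol⁻¹)
    target ⇌ isomer of the product (K = 0.440, k = 0.00275 s⁻¹, Ea = 93.0 kJ mol⁻¹, ΔH = −49.0 kJ mol⁻¹)
    precatalyst ⇌ free catalyst (K = 0.650, k = 0.0922 s⁻¹, Ea = 71.0 kJ mol⁻¹, ΔH = −2.00 kJ mol⁻¹)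
    catalyst intermediate C → catalyst intermediate D (k = 16.3 s⁻¹, Ea = 74.0 kJ mol⁻¹)
    (constants at 25 °C)

A neighbour charged with 0.31 M of substrate has a ceiling of 40.6%, and the keep share of 0.699 turns that into 28.4%. That neighbour flask holds 28.2% of target.

All runs are simulated with made-up constants; noise was put on by code.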